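The target is cut at C5–C6 (benzofuran numbering). The cis β-hydroxy ketone C6(OH)–C7–C1′(=O) is carried as a 4,5-dihydroisoxazole, and the enol ether C4(OMe)=C5 as a 1-methoxyvinyl group on a trans-2,3-disubstituted dihydrofuran. In the key step a Lewis acid ionises the isoxazoline's C6 methyl acetal; the diene terminus C5 attacks the oxocarbenium ion, closing the cyclohexadiene ring, setting C6 cis to C7 through the ring fusion and delivering the C4 methyl dienol ether in one operation. The step exploits the 1,3-relationship of O6 and C1′ across C7 and the 1,3-dioxygenated diene O1–C7a=C3a–C4(OMe)=C5. Hydrogenolysis of the N–O bond then unmasks the target.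

Key step: step 11

Remark 1: atom labels (O1, C2, C3, C3a, C4–C7, C7a; C1′ = ketone carbon of the side chain) follow the benzofuran numbering of the target and are used for all intermediates.
Remark 2: the acetal carbon C6 of 14–17 is drawn as the trans anomer; both anomers give the same oxocarbenium ion. Aldehyde 8 is drawn as the aldehyde although its conjugated enol should predominate.
Remark 3: it is assumed that the quinidine-derived catalyst of step 3 gives the (4R,5R) series; if the sense proves opposite, the quinine-derived pseudoenantiomer (DHQ)2PHAL takes its place.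
Remark 4: the enol ethers 16–19 and 21 are acid-labile and are assumed to be handled on base-washed supports.

Step 1
Reactants: 1 5-bromo-2-hydroxybenzaldehyde
Product: 2 5-bromo-2-[(triisopropylsilyl)oxy]benzaldehyde
Conditions: iPr3SiCl, imidazole, DMF, 25 °C
Reagents that add atoms: chlorotriisopropylsilane, CC(C)[Si](Cl)(C(C)C)C(C)C
Why: Silyl ether formation at the phenol blocks the coumarin-forming lactonisation that a free salicylaldehyde would undergo in step 2 and gives an ether that should tolerate the amines, the Grignard reagent and the lithium amide used later.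

Step 2
Reactants: 2 silyl-protected aldehyde; 3 methyl 3-oxobutanoate
Product: 4 methyl (2Z)-2-acetyl-3-{5-bromo-2-[(triisopropylsilyl)oxy]phenyl}prop-2-enoate
Conditions: piperidine (10 mol %), AcOH (10 mol %), toluene, 4 Å MS, 40 °C
Reagents that add atoms: none
Why: Knoevenagel condensation of the aryl aldehyde with the active methylene compound should give the alkylidene β-keto ester (Z isomer expected as the major one, the isomers interconverting under amine catalysis), which is the 1-oxadiene for the annulation.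

Step 3
Reactants: 4 alkylidene β-keto ester; 5 1-bromopropan-2-one
Product: 6 methyl (4R,5R)-5-acetyl-4-{5-bromo-2-[(triisopropylsilyl)oxy]phenyl}-2-methyl-4,5-dihydrofuran-3-carboxylate
Conditions: (DHQD)2PHAL (20 mol %), Cs2CO3, MeCN, 0 → 25 °C
Reagents that add atoms: none
Why: Formal [4+1] annulation through a catalytic chiral ammonium ylide (interrupted Feist–Benary type): Michael addition of the cinchona-bound acetonyl ylide to the alkylidene carbon sets C3 under catalyst control, and 5-exo-tet O-alkylation by the ketone enolate oxygen with release of the amine closes the dihydrofuran with C2 trans to C3 (anti-periplanar displacement, and C2 can equilibrate next to the acetyl group).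

Step 4
Reactants: 6 acetyl dihydrofuran
Product: 7 methyl (4R,5R)-4-{5-bromo-2-[(triisopropylsilyl)oxy]phenyl}-5-(2-hydroxypropan-2-yl)-2-methyl-4,5-dihydrofuran-3-carboxylate
Conditions: MeMgBr (1.2 equiv), THF, −78 °C
Reagents that add atoms: methylmagnesium bromide, C[Mg]Br
Why: Grignard addition should be chemoselective for the α-alkoxy methyl ketone over the vinylogous carbonate ester, which is deactivated by the ring oxygen, and creates the tertiary alcohol without touching C2 or C3.

Step 5
Reactants: 7 tertiary alcohol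
Product: 8 methyl (4R,5R)-4-{5-bromo-2-[(triisopropylsilyl)oxy]phenyl}-5-(2-hydroxypropan-2-yl)-2-(2-oxoethyl)-4,5-dihydrofuran-3-carboxylate
Conditions: LiN(iPr)2 (3.3 equiv), THF, −78 °C; HCO2Et, −78 → 0 °C; aq NH4Cl
Reagents that add atoms: ethyl formate, CCOC=O
Why: After the alkoxide has formed, vinylogous (γ) deprotonation of the C7 methyl group of the β-alkoxy acrylate and Claisen-type formylation of the dienolate at its γ-carbon (the α-carbon C3a is fully substituted) should give the C6 aldehyde, which is held as its stabilised vinylogous-acid enolate until work-up.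

Step 6
Reactants: 9 3-phenylpropanal
Product: 10 3-phenylpropanal oxime
Conditions: NH2OH·HCl, NaOAc, EtOH/H2O, 25 °C
Reagents that add atoms: hydroxylamine hydrochloride, NO.Cl
Why: Oxime condensation of an unhindered aldehyde (E/Z mixture, both isomers usable).

Step 7
Reactants: 10 oxime
Product: 11 N-hydroxy-3-phenylpropanimidoyl chloride
Conditions: N-chlorosuccinimide, DMF, 25 °C
Reagents that add atoms: N-chlorosuccinimide, ClN1C(=O)CCC1=O
Why: Chlorination of the aldoxime gives the hydroximoyl chloride, the storable precursor from which base releases the nitrile oxide.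

Step 8
Reactants: 8 aldehyde; 11 hydroximoyl chloride; 12 (2S)-2-[diphenyl(trimethylsilyloxy)methyl]pyrrolidine
Product: 15 methyl (4R,5R)-4-{5-bromo-2-[(triisopropylsilyl)oxy]phenyl}-5-(2-hydroxypropan-2-yl)-2-[(4S,5R)-5-methoxy-3-(2-phenylethyl)-4,5-dihydro-1,2-oxazol-4-yl]-4,5-dihydrofuran-3-carboxylate, via E-enamine 13 (not isolated), via aminal cycloadduct 14 (not isolated)
Conditions: 12 (1.05 equiv), 4 Å MS, CH2Cl2, 25 °C; then 11, Et3N, 0 °C; then MeOH, pyridinium 4-methylbenzenesulfonate (1.1 equiv), 0 → 25 °C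
Reagents that add atoms: methanol, CO
Why: Condensation gives the push–pull E-enamine, whose Huisgen [3+2] cycloaddition with the nitrile oxide released from 11 joins C1′ to the nucleophilic C7 and the dipole oxygen to C6, the diphenyl(silyloxy)methyl group shielding one face of the s-trans enamine so that C7 is set by the auxiliary (C6 follows trans, suprafacially), and acid-mediated exchange of the amine for methanol through the oxocarbenium ion then gives the stable methyl acetal and returns the auxiliary.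

Step 9
Reactants: 15 methoxyisoxazoline ester
Product: 16 2-[(2R,3R)-3-{5-bromo-2-[(triisopropylsilyl)oxy]phenyl}-5-[(4S,5R)-5-methoxy-3-(2-phenylethyl)-4,5-dihydro-1,2-oxazol-4-yl]-4-(1-methoxyethenyl)-2,3-dihydrofuran-2-yl]propan-2-ol
Conditions: Cp2Ti(CH2)(Cl)AlMe2 (3 equiv), pyridine, THF/toluene, −40 → 0 °C; aq NaOH
Reagents that add atoms: Cp2Ti(CH2)(Cl)AlMe2 (Tebbe reagent), C[Al-]1(C)C[Ti](C2C=CC=C2)(C2C=CC=C2)[Cl+]1
Why: Tebbe methylenation converts the only ester present (the C4 vinylogous carbonate) into the 1-methoxyvinyl group, so that C4 keeps its methoxy oxygen and C5 enters as the methylene carbon, while the non-basic titanium methylidene should leave acetal, aryl bromide and silyl ether alone and the free tertiary alcohol only consumes one more equivalent.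

Step 10
Reactants: 16 bromo methoxydiene
Product: 17 methyl 3-[(2R,3R)-2-(2-hydroxypropan-2-yl)-5-[(4S,5R)-5-methoxy-3-(2-phenylethyl)-4,5-dihydro-1,2-oxazol-4-yl]-4-(1-methoxyethenyl)-2,3-dihydrofuran-3-yl]-4-[(triisopropylsilyl)oxy]benzoate
Conditions: CO (1 atm), MeOH (10 equiv), Pd(OAc)2 (5 mol %), Xantphos (6 mol %), Et3N, toluene, 70 °C
Reagents that add atoms: carbon monoxide, [C-]#[O+]; methanol, CO
Why: Palladium-catalysed methoxycarbonylation (oxidative addition of zerovalent palladium to the aryl bromide, CO insertion, methanolysis) installs the benzoate only now, because an aryl ester present in step 9 would have been methylenated as well, and the amine-buffered medium should be harmless to the acid-labile diene and acetal.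

Step 11
Reactants: 17 methoxydiene acetal
Product: 19 cis-fused tricyclic isoxazoline of the target skeleton (ring C7–C1′=N–O–C6 in place of ketone and C6 hydroxyl; free phenol; free tertiary alcohol; 2R,3R,6R,7R), via silylated tricycle 18 (not isolated)
Conditions: Me3SiOTf (2.5 equiv), 2,6-di-tert-butyl-4-methylpyridine, CH2Cl2, −78 °C; Et3N; then Bu4NF, AcOH, THF, 0 °C
Reagents that add atoms: none
Why: Me3SiOTf first silylates the tertiary alcohol and then ionises the C6 methyl acetal of 17 to a cyclic oxocarbenium ion stabilised by the ring N–O oxygen; the nucleophilic terminus C5 of the diene O1–C7a=C3a–C4(OMe)=C5 adds to C6, and the resulting 1,3-dialkoxyallyl cation is discharged by loss of a C5 proton, which restores the C4 methyl enol ether inside the new ring. The closest known reaction type is the intramolecular Mukaiyama–Prins cyclisation of enol ethers onto oxocarbenium ions made from cyclic acetals, including Lewis-acid C–C bond formation at the oxygen-bearing carbon of N–O heterocycles. The six-membered carbocycle closes in a 6-(enolendo)-exo-trig mode. The new stereocenter C6 is controlled by C7: the four-atom tether C7a–C3a–C4–C5 can reach the planar oxocarbenium carbon only from the face on which C7 holds C7a, so the five/six ring fusion is necessarily cis and O6 ends cis to C1′. The step needs C–C bond formation to outrun loss of the C7 proton (which would aromatise the isoxazoline to an isoxazole) and needs the final proton to leave from C5 and not from C7; the intramolecular six-ring closure at −78 °C, the hindered non-nucleophilic base and the tertiary ring-fusion position of H–C7 are relied on for both. Buffered fluoride then removes both silyl groups in the same flask.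

Step 12
Reactants: 19 tricyclic isoxazoline
Product: 21 methyl 4-hydroxy-3-[(2R,3R,6R,7R)-6-hydroxy-2-(2-hydroxypropan-2-yl)-4-methoxy-7-(3-phenylpropanoyl)-2,3,6,7-tetrahydro-1-benzofuran-3-yl]benzoate, via β-hydroxy imine 20 (not isolated)
Conditions: H2 (1 atm), Raney Ni, B(OH)3, MeOH/H2O (5:1), 0 °C
Reagents that add atoms: water, O
Why: Hydrogenolysis of the weak N–O bond over Raney Ni gives the β-hydroxy imine, which the boric acid buffer hydrolyses at once to the ketone, a method that conserves the α-carbon (C7) and the carbinol carbon (C6) and should leave the enol ether double bonds and the aryl ester alone.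

Compound list
1 | 5-bromo-2-hydroxybenzaldehyde | O=Cc1cc(Br)ccc1O | starting material
2 | 5-bromo-2-[(triisopropylsilyl)oxy]benzaldehyde | O=Cc1cc(Br)ccc1O[Si](C(C)C)(C(C)C)C(C)C | intermediate
3 | methyl 3-oxobutanoate (methyl acetoacetate) | COC(=O)CC(C)=O | starting material
4 | methyl (2Z)-2-acetyl-3-{5-bromo-2-[(triisopropylsilyl)oxy]phenyl}prop-2-enoate | CC(=O)/C(C(=O)OC)=C/c1cc(Br)ccc1O[Si](C(C)C)(C(C)C)C(C)C | intermediate
5 | 1-bromopropan-2-one (bromoacetone) | CC(=O)CBr | starting material
6 | methyl (4R,5R)-5-acetyl-4-{5-bromo-2-[(triisopropylsilyl)oxy]phenyl}-2-methyl-4,5-dihydrofuran-3-carboxylate | Brc1ccc(O[Si](C(C)C)(C(C)C)C(C)C)c(c1)[C@@H]1C(C(=O)OC)=C(C)O[C@H]1C(C)=O | intermediate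
7 | methyl (4R,5R)-4-{5-bromo-2-[(triisopropylsilyl)oxy]phenyl}-5-(2-hydroxypropan-2-yl)-2-methyl-4,5-dihydrofuran-3-carboxylate | Brc1ccc(O[Si](C(C)C)(C(C)C)C(C)C)c(c1)[C@@H]1C(C(=O)OC)=C(C)O[C@H]1C(C)(C)O | intermediate
8 | methyl (4R,5R)-4-{5-bromo-2-[(triisopropylsilyl)oxy]phenyl}-5-(2-hydroxypropan-2-yl)-2-(2-oxoethyl)-4,5-dihydrofuran-3-carboxylate | Brc1ccc(O[Si](C(C)C)(C(C)C)C(C)C)c(c1)[C@@H]1C(C(=O)OC)=C(CC=O)O[C@H]1C(C)(C)O | intermediate
9 | 3-phenylpropanal | O=CCCc1ccccc1 | starting material
10 | 3-phenylpropanal oxime (E/Z mixture) | ON=CCCc1ccccc1 | intermediate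
11 | N-hydroxy-3-phenylpropanimidoyl chloride | ON=C(Cl)CCc1ccccc1 | intermediate
12 | (2S)-2-[diphenyl(trimethylsilyloxy)methyl]pyrrolidine | C[Si](C)(C)OC(c1ccccc1)(c1ccccc1)[C@@H]1CCCN1 | starting material
13 | methyl (4R,5R)-4-{5-bromo-2-[(triisopropylsilyl)oxy]phenyl}-2-[(E)-2-{(2S)-2-[diphenyl(trimethylsilyloxy)methyl]pyrrolidin-1-yl}ethenyl]-5-(2-hydroxypropan-2-yl)-4,5-dihydrofuran-3-carboxylate (E-enamine) | Brc1ccc(O[Si](C(C)C)(C(C)C)C(C)C)c(c1)[C@@H]1C(C(=O)OC)=C(/C=C/N2CCC[C@H]2C(c2ccccc2)(c2ccccc2)O[Si](C)(C)C)O[C@H]1C(C)(C)O | intermediate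
14 | methyl (4R,5R)-4-{5-bromo-2-[(triisopropylsilyl)oxy]phenyl}-2-[(4S,5R)-5-{(2S)-2-[diphenyl(trimethylsilyloxy)methyl]pyrrolidin-1-yl}-3-(2-phenylethyl)-4,5-dihydro-1,2-oxazol-4-yl]-5-(2-hydroxypropan-2-yl)-4,5-dihydrofuran-3-carboxylate (aminal cycloadduct) | Brc1ccc(O[Si](C(C)C)(C(C)C)C(C)C)c(c1)[C@@H]1C(C(=O)OC)=C(O[C@H]1C(C)(C)O)[C@@H]1C(CCc2ccccc2)=NO[C@H]1N1CCC[C@H]1C(c1ccccc1)(c1ccccc1)O[Si](C)(C)C | intermediate
15 | methyl (4R,5R)-4-{5-bromo-2-[(triisopropylsilyl)oxy]phenyl}-5-(2-hydroxypropan-2-yl)-2-[(4S,5R)-5-methoxy-3-(2-phenylethyl)-4,5-dihydro-1,2-oxazol-4-yl]-4,5-dihydrofuran-3-carboxylate | Brc1ccc(O[Si](C(C)C)(C(C)C)C(C)C)c(c1)[C@@H]1C(C(=O)OC)=C(O[C@H]1C(C)(C)O)[C@@H]1C(CCc2ccccc2)=NO[C@H]1OC | intermediate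
16 | 2-[(2R,3R)-3-{5-bromo-2-[(triisopropylsilyl)oxy]phenyl}-5-[(4S,5R)-5-methoxy-3-(2-phenylethyl)-4,5-dihydro-1,2-oxazol-4-yl]-4-(1-methoxyethenyl)-2,3-dihydrofuran-2-yl]propan-2-ol | Brc1ccc(O[Si](C(C)C)(C(C)C)C(C)C)c(c1)[C@@H]1C(C(=C)OC)=C(O[C@H]1C(C)(C)O)[C@@H]1C(CCc2ccccc2)=NO[C@H]1OC | intermediate
17 | methyl 3-[(2R,3R)-2-(2-hydroxypropan-2-yl)-5-[(4S,5R)-5-methoxy-3-(2-phenylethyl)-4,5-dihydro-1,2-oxazol-4-yl]-4-(1-methoxyethenyl)-2,3-dihydrofuran-3-yl]-4-[(triisopropylsilyl)oxy]benzoate | COC(=O)c1ccc(O[Si](C(C)C)(C(C)C)C(C)C)c(c1)[C@@H]1C(C(=C)OC)=C(O[C@H]1C(C)(C)O)[C@@H]1C(CCc2ccccc2)=NO[C@H]1OC | intermediate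
18 | silylated tricycle: compound 19 carrying a triisopropylsilyl ether on the phenol and a trimethylsilyl ether on the tertiary alcohol (2R,3R,6R,7R) | COC(=O)c1ccc(O[Si](C(C)C)(C(C)C)C(C)C)c(c1)[C@@H]1C2=C(O[C@H]1C(C)(C)O[Si](C)(C)C)[C@@H]1C(CCc3ccccc3)=NO[C@@H]1C=C2OC | intermediate
19 | cis-fused tricyclic isoxazoline: the 4-methoxy-2,3,6,7-tetrahydrobenzofuran of the target in which C7 carries C1′(CH2CH2Ph)=N and the N–O oxygen is bound to C6; 3-(2-hydroxy-5-methoxycarbonylphenyl) and 2-(2-hydroxypropan-2-yl) as in the target; 2R,3R,6R,7R | COC(=O)c1ccc(O)c(c1)[C@@H]1C2=C(O[C@H]1C(C)(C)O)[C@@H]1C(CCc3ccccc3)=NO[C@@H]1C=C2OC | intermediate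
20 | methyl 4-hydroxy-3-[(2R,3R,6R,7R)-6-hydroxy-2-(2-hydroxypropan-2-yl)-7-(1-imino-3-phenylpropyl)-4-methoxy-2,3,6,7-tetrahydro-1-benzofuran-3-yl]benzoate (β-hydroxy imine) | COC(=O)c1ccc(O)c(c1)[C@@H]1C2=C(O[C@H]1C(C)(C)O)[C@H](C(=N)CCc3ccccc3)[C@H](O)C=C2OC | intermediate
21 | methyl 4-hydroxy-3-[(2R,3R,6R,7R)-6-hydroxy-2-(2-hydroxypropan-2-yl)-4-methoxy-7-(3-phenylpropanoyl)-2,3,6,7-tetrahydro-1-benzofuran-3-yl]benzoate | COC(=O)c1ccc(O)c([C@@H]2C3=C(O[C@H]2C(C)(C)O)[C@H](C(=O)CCc2ccccc2)[C@H](O)C=C3OC)c1 | target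

Total step count: 12 (steps 6 and 7 prepare the nitrile oxide precursor). Longest linear sequence: 10 (steps 1–5 and 8–12).

Steps most likely to fail

Step 11. The oxocarbenium ion may lose the C7 proton before the diene reaches it (aromatisation to an isoxazole). The cation formed after ring closure may shed the C7 instead of the C5 proton. The dienol ether product may also re-ionise at its allylic C6–O bond under the Lewis acid. The fallback changes the nucleophile and makes the enol ether after the ring. It sets out from 17: the 1-methoxyvinyl group is hydrolysed selectively (oxalic acid on wet silica gel, CH2Cl2, 0 °C) to the methyl ketone F1. Kinetic enolisation of the acetyl group with silylation of both oxygens (LiN(SiMe3)2, Me3SiCl, THF, −78 °C) gives the 2-silyloxydiene F2. Me3SiOTf (10 mol %) in CH2Cl2 at −78 °C, without base, should then close C5 onto the C6 acetal in a Mukaiyama aldol-type reaction and give the acid-stable tricyclic vinylogous ester ketone F3. O-Methylation of its carbonyl oxygen (MeOTf, 2,6-di-tert-butyl-4-methylpyridine, CH2Cl2, −40 °C, then Et3N) with loss of a C5 proton leads to 18, where the fallback comes back to the route before the fluoride treatment of step 11.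

Step 8. Face discrimination in the cycloaddition to the push–pull enamine may be incomplete, and the aminal or the acetal may lose amine or methanol with aromatisation to the isoxazole during the exchange. The fallback gives up the auxiliary and sets out from 8. O-Methylation of the enol (dimethyl sulfate, K2CO3, acetone, 25 °C) gives the methyl enol ether F4. Cycloaddition with the nitrile oxide from 11 (Et3N, CH2Cl2, 0 °C) should give 15 together with its (4R,5S)-isoxazoline diastereomer F5 in comparable amounts. The two diastereomers are separated by chromatography, and the fallback comes back to the route at 15.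

Step 12. The dienol ether may be hydrogenated or hydrolysed in the slightly acidic medium, or the β-hydroxy ketone may lose water and aromatise. The fallback cleaves the N–O bond without hydrogen or boric acid and before the polar groups are freed. It sets out from 18, isolated after an aqueous NaHCO3 work-up of step 11 in place of the fluoride treatment. Mo(CO)6 in MeCN/H2O at 70 °C should give the silyl-protected β-hydroxy ketone F6. Buffered fluoride (Bu4NF, AcOH, THF, 0 °C) then removes both silyl groups, and the fallback comes back to the route at 21.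

Further compounds
F1 | step 11 | methyl 3-[(2R,3R)-4-acetyl-2-(2-hydroxypropan-2-yl)-5-[(4S,5R)-5-methoxy-3-(2-phenylethyl)-4,5-dihydro-1,2-oxazol-4-yl]-2,3-dihydrofuran-3-yl]-4-[(triisopropylsilyl)oxy]benzoate | COC(=O)c1ccc(O[Si](C(C)C)(C(C)C)C(C)C)c(c1)[C@@H]1C(C(C)=O)=C(O[C@H]1C(C)(C)O)[C@@H]1C(CCc2ccccc2)=NO[C@H]1OC
F2 | step 11 | methyl 3-[(2R,3R)-5-[(4S,5R)-5-methoxy-3-(2-phenylethyl)-4,5-dihydro-1,2-oxazol-4-yl]-4-[1-(trimethylsilyloxy)ethenyl]-2-[2-(trimethylsilyloxy)propan-2-yl]-2,3-dihydrofuran-3-yl]-4-[(triisopropylsilyl)oxy]benzoate | COC(=O)c1ccc(O[Si](C(C)C)(C(C)C)C(C)C)c(c1)[C@@H]1C(C(=C)O[Si](C)(C)C)=C(O[C@H]1C(C)(C)O[Si](C)(C)C)[C@@H]1C(CCc2ccccc2)=NO[C@H]1OC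
F3 | step 11 | tricyclic ketone: compound 18 with C4=O and C5H2 in place of the C4 methyl enol ether (2R,3R,6R,7R) | COC(=O)c1ccc(O[Si](C(C)C)(C(C)C)C(C)C)c(c1)[C@@H]1C2=C(O[C@H]1C(C)(C)O[Si](C)(C)C)[C@@H]1C(CCc3ccccc3)=NO[C@@H]1CC2=O
F4 | step 8 | methyl (4R,5R)-4-{5-bromo-2-[(triisopropylsilyl)oxy]phenyl}-5-(2-hydroxypropan-2-yl)-2-[(E)-2-methoxyethenyl]-4,5-dihydrofuran-3-carboxylate | Brc1ccc(O[Si](C(C)C)(C(C)C)C(C)C)c(c1)[C@@H]1C(C(=O)OC)=C(/C=C/OC)O[C@H]1C(C)(C)O
F5 | step 8 | methyl (4R,5R)-4-{5-bromo-2-[(triisopropylsilyl)oxy]phenyl}-5-(2-hydroxypropan-2-yl)-2-[(4R,5S)-5-methoxy-3-(2-phenylethyl)-4,5-dihydro-1,2-oxazol-4-yl]-4,5-dihydrofuran-3-carboxylate | Brc1ccc(O[Si](C(C)C)(C(C)C)C(C)C)c(c1)[C@@H]1C(C(=O)OC)=C(O[C@H]1C(C)(C)O)[C@H]1C(CCc2ccccc2)=NO[C@@H]1OC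
F6 | step 12 | methyl 3-[(2R,3R,6R,7R)-6-hydroxy-4-methoxy-7-(3-phenylpropanoyl)-2-[2-(trimethylsilyloxy)propan-2-yl]-2,3,6,7-tetrahydro-1-benzofuran-3-yl]-4-[(triisopropylsilyl)oxy]benzoate | COC(=O)c1ccc(O[Si](C(C)C)(C(C)C)C(C)C)c(c1)[C@@H]1C2=C(O[C@H]1C(C)(C)O[Si](C)(C)C)[C@H](C(=O)CCc3ccccc3)[C@H](O)C=C2OC
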